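- I decide to follow one ratio through this flask: target over everything else on the plateau, divided by the equivalents of partner.

| setting | larch | alder | ash | flask |
|---|---|---|---|---|
| substrate | 0.52 M | 1.2 M | 0.78 M | 0.78 M |
| partner | 2 equiv | 2 equiv | 1 equiv | 2.00 equiv |
| remark | run made earlier | run made earlier | run made earlier |  |
| time |  |  |  | 2.5 min |

- larch (time / s: target / %, crystals / %, substrate / %): 12.0: 10.9, 8.4, 37.7; 25.0: 34.1, 32.6, 13.0; 40.0: 53.4, 51.8, 2.9; 50.0: 60.7, 58.2, 2.0; 60.0: 63.6, 62.3, 0.8; 80.0: 66.3, 64.9, 0.4; 90.0: 67.7, 64.6, 0.2
- alder (time / s: target / %, crystals / %, substrate / %): 12.0: 18.6, 16.3, 37.5; 25.0: 44.3, 44.3, 13.9; 40.0: 60.2, 60.1, 4.4; 50.0: 65.6, 64.0, 2.4; 60.0: 66.9, 66.8, 1.8; 80.0: 67.7, 66.6, 0; 90.0: 68.6, 66.5, 0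
- ash (time / s: target / %, crystals / %, substrate / %): 10.0: 4.6, 3.8, 44.9; 15.0: 12.1, 10.3, 29.8; 25.0: 23.2, 22.5, 13.2; 50.0: 40.7, 39.7, 1.4; 90.0: 49.1, 47.3, 0.4

(scatter of a reading: 0.5 percentage points)

* amount of target and crystals together at 2.5 min, in percent of the substrate charged
* concentration of target in solution at 2.5 min, in percent of saturation

- what is said of target includes crystals
- crystals is a solid; its amount is given per volume of the solution
- what was read earlier has a scatter of 0.5 percentage points, one standard deviation

- The first reading of the larch run gives substrate a first-order constant of 0.0813 /s, so a half-life of 8.53 s. The asked 2.5 min is 17.6 such half-lives, so I reckon on the plateau.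
- Larch and alder differ by a factor of 2.31 in concentration, yet their last target readings are 67.7% and 68.6%. Concentration therefore moves the plateau little across this range.
- Their mean gives the selectivity per equivalent, s, the plateau target-to-rest ratio per equivalent of partner: 1.07.
- With 2.00 equiv, target is s·eq/(1 + s·eq), where eq is the equivalents charged: 68.2%.
- The weak link is the ash run, which gives a lower 0.965. Ash was charged with 1 equiv of partner, larch and alder with 2 equiv like this flask, so I take s from larch and alder for this flask and treat it as a reading that may shift with the equivalents.
- Target and crystals stay close from the first readings, so I expect the solution at about 100% of saturation.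
- The forecast gives 68% (66.8% to 69.2%) and 100% (98% to 104%), holding that “Final yield depends on equivalents”.
- The flask gives 67.7% and 100%.

    2 open intermediate → homo product (k = 0.100 /M/s)
    crystals ⇌ target, rate k2*(cs2 - [target]) while solid is left; crystals form when [target] > cs2 (solubility = 11.0 mM, k = 4.80 /s)
    substrate → open intermediate (k = 0.0810 /s)
    open intermediate + second intermediate → target (k = 0.180 /M/s)
    partner → second intermediate (k = 0.0300 /s)

- This flask's own ratio is 1.05 per equivalent, beside s at 1.07. At 0.379 min in this flask, substrate's step has a half-life of 0.14 min, shorter than the 0.39 min of partner's path alone, and homo product ends at 32.3%.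
- For the neighbour with 3.40 equiv of partner, s gives 78.4%. The computed neighbour gives 79.2%.

The readings are calculated from invented constants; noise was put on by code.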